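All runs are simulated on assumed constants.

A small charge of substrate stands in an excess of reagent in blue, and this plate raises the substrate charge flask by flask while the reagent stays at 0.715 M. The earlier run, eta, was made with more reagent.

| flask | substrate | reagent | remark | time |
|---|---|---|---|---|
| eta | 0.080 M | 1.1 M | run made earlier |  |
| blue | 0.080 M | 0.715 M |  | 5.0 d |
| ochre | 0.20 M | 0.715 M |  | 5.0 d |
| teal | 0.60 M | 0.715 M |  | 5.0 d |
| amber | 2.0 M | 0.715 M |  | 5.0 d |

- eta (time / h: target / %): 3.00: 0; 5.00: 2.4; 8.00: 6.6; 12.0: 10.1; 20.0: 17.3; 30.0: 23.2; 40.0: 26.7

(scatter of a reading: 1 percentage point)

1. [target] at the end for blue, ochre, teal, amber, in this order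
2. the course of these numbers from the first flask to the last (rises, then falls / falls, then rises / rises all the way / falls all the way / hardly changes)

- steps that have been proposed: substrate <-> intermediate A; substrate + reagent -> intermediate B; intermediate B <-> intermediate C; reagent + intermediate B -> target; target -> over-reaction product
- "hardly changes" means that all values lie within two and a half points (for a concentration: within two and a half percent of the largest)

The proposed steps turn substrate and reagent into intermediate B, and intermediate B with further reagent into target. Substrate can also turn aside to intermediate A, intermediate B can pass to intermediate C, and target goes on to over-reaction product. So each target costs two reagent. Half the reagent charge, 0.357 M, is therefore the reagent ceiling: the most target this reagent can pay for, whatever the rates. A substrate charge below it leaves substrate as the limiting reagent, as in ochre, while above it, as in teal, reagent takes that part.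

Two chemists dispute the row. The first treats eta as a fixed yield: its last reading is 26.7% of the charge, percent should not care about the charge, so target rises all the way and amber reaches 0.534 M. The second replies that this stands above the ceiling. She makes the forecast: 0.018 M, 0.04 M, 0.05 M and 0.003 M, so rises, then falls, because in amber “the first step eats the reagent within hours”.

The simulation gives 0.0167 M, 0.0370 M, 0.0619 M and 0.0180 M, so rises, then falls, and the shape goes to the second chemist. They part at amber, which holds 6.00 times the forecast's figure. The first chemist keeps the small charges, with a local order of 0.93 in blue and 0.78 in ochre. The row turns at 0.58 M, beyond the charge that equals the ceiling.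

    substrate ⇌ intermediate A (K = 3.10, k = 1.95 × 10⁻⁵ /s)
    substrate + reagent → intermediate B (k = 2.21 × 10⁻⁵ /M/s)
    intermediate B ⇌ intermediate C (K = 0.247, k = 1.54 × 10⁻⁵ /s)
    reagent + intermediate B → target (k = 9.88 × 10⁻⁶ /M/s)
    target → over-reaction product (k = 5.15 × 10⁻⁶ /s)

Part of what amber falls short of its ceiling is the over-reaction step: with that step taken away, amber ends at 0.0968 M, a quarter of the 0.357 M its reagent could pay for, and reagent stands at 0.27% of its charge after 5.00 d. Blue is the opposite case, since its reagent ceiling lies 4.46 times above its substrate charge, so the substrate charge 0.080 M is the bound. Blue's 0.0167 M rests on two things acting together: the backward run from intermediate C to intermediate B, without which blue ends at 0.00476 M, and the length of the run, since blue taken to 50.0 d ends at 5.78 × 10⁻⁶ M.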